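**Early turnovers.** At early times I counted turnovers, one for each starting material that a free catalyst had turned into target or isomer of the product, in the gamma and epsilon runs, which differ in their second substrate.

| setting | gamma | delta | epsilon | Saturday's | Friday's | Sunday's |
|---|---|---|---|---|---|---|
| starting material | 0.050 M | 0.050 M | 0.050 M | 0.050 M | 0.050 M | 0.050 M |
| second substrate | 1.3 equiv | 2.3 equiv | 6.8 equiv | 6.20 equiv | 2.50 equiv | 1.00 equiv |
| free catalyst | 0.5 mol% | 0.5 mol% | 0.5 mol% | 0.5 mol% | 0.5 mol% | 0.5 mol% |
| remark | run made earlier | run made earlier | run made earlier |  |  |  |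
| time |  |  |  | 6.0 min | 6.0 min | 6.0 min |

| run | time / min | isomer of the product / % | starting material / % | target / % | catalyst intermediate A / % |
|---|---|---|---|---|---|
| gamma | 0.500 | 6 | 28 | 49 | 2 |
| gamma | 0.833 | 7 | 10 | 66 | 0 |
| gamma | 1.50 | 9 | 4 | 69 | 1 |
| gamma | 3.00 | 9 | 0 | 75 | 0 |
| gamma | 6.00 | 7 | 2 | 71 | 2 |
| delta | 1.33 | 8 | 5 | 62 | 0 |
| delta | 2.50 | 8 | 0 | 70 | 0 |
| delta | 4.00 | 7 | 1 | 70 | 0 |
| delta | 5.00 | 7 | 2 | 70 | 1 |
| delta | 6.00 | 9 | 0 | 68 | 0 |
| epsilon | 0.500 | 8 | 52 | 20 | 2 |
| epsilon | 0.833 | 7 | 33 | 29 | 0 |
| epsilon | 1.50 | 4 | 17 | 42 | 0 |
| epsilon | 3.00 | 11 | 6 | 51 | 1 |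
| epsilon | 6.00 | 10 | 0 | 55 | 0 |

(standard deviation of a reading: 1.5 percentage points)

- a reading or a percentage of target counts all its forms, free or not

- which of these there is most of at the end, counted by the starting material in it, Saturday's (starting material / target / catalyst intermediate A / isomer of the product)
- which of these there is most of at the end, counted by the starting material in it, Friday's (starting material / target / catalyst intermediate A / isomer of the product)
- which of these there is most of at the end, counted by the starting material in it, Sunday's (starting material / target / catalyst intermediate A / isomer of the product)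
- amount of the one of these that there is most of at the end, in percent of the starting material charged, Saturday's
- amount of the one of these that there is most of at the end, in percent of the starting material charged, Friday's
- amount of the one of these that there is most of at the end, in percent of the starting material charged, Sunday's

By 0.500 min each catalyst in the gamma run had made, on average and by the readings, 110 turnovers. In the epsilon run it had made 56.0, about half as many, so more second substrate went with slower turnover.

**The shortfall.** Over its last two readings the gamma run showed a shortfall of 18.0 %. By shortfall, a mass-balance gap, I mean the part of the charge that starting material, target and isomer together no longer hold; catalyst intermediate A I did not count, as the catalyst loading of 0.5 mol% bounds it. The delta run showed 22.0 %, and the last epsilon reading 35.0 %. The epsilon shortfall had stood at 20.0 % at 0.500 min, and the gamma one at 17.0 %. At 1.50 min the epsilon run still held more starting material, 17 % against 4 %. So I took the shortfall to grow while starting material lasts.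

**The line.** A straight line in equivalents through gamma and epsilon gave 21.1 % for the delta run, which it had not used, and delta read 22.0 %. For Saturday's the line gave 33.1 %, for Friday's 21.7 %, and for Sunday's 17.1 %. The late isomer readings average 8.83 %. Subtracting both from the charge, and counting no starting material left, as the epsilon run read 0 % at 6.00 min, I committed to target at 58.0 %, 69.5 % and 74.1 %, in that order.

**Weak link.** Sunday's 1.00 equiv lies below every run, so I reforged its shortfall from the nearest pair, gamma and delta, and got 16.8 %, which left my number standing.

**The result.** The forecast gave target at 57 %, 69 % and 70 %, in the same order, lower than mine on Sunday's, holding that “the mass balance worsens with excess, so unseen losses grow”. At 6.0 min target led in each flask, with 57.0 % on Saturday's, 68.7 % on Friday's and 74.9 % on Sunday's.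

    starting material + free catalyst ⇌ catalyst intermediate A (K = 35.0 M⁻¹, k = 320 M⁻¹ s⁻¹)
    catalyst intermediate A → free catalyst + target (k = 55.0 s⁻¹)
    second substrate + free catalyst ⇌ catalyst intermediate B (K = 32.0 M⁻¹, k = 47.0 M⁻¹ s⁻¹)
    catalyst intermediate B → free catalyst + second product (k = 1.90 s⁻¹)
    target ⇌ isomer of the product (K = 1.30, k = 0.0230 s⁻¹)
    crystals ⇌ target, rate k6*(cs6 - [target]) while solid is left; crystals form when [target] > cs6 (solubility = 3.60 mM, k = 0.410 s⁻¹)
    2 starting material → homo dimer (k = 0.150 M⁻¹ s⁻¹)

Sunday's shortfall came to 15.7 %, and its homo dimer, counted as two starting material, stood at 15.7 %. The neighbouring flask repeats Sunday's recipe at 0.020 M of starting material. Its target 64.4 % and isomer 23.4 % leave a shortfall of 12.2 %, with homo dimer at 12.2 %. Its crystals, counted in target, reached 46.4 %, against 67.7 % in Sunday's flask.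

The runs are simulated with constants of no real substance.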